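## Retrosynthetic overview

1. The last operation is fluoride removal of four silyl groups from the fully assembled skeleton. All six stereocentres are in place before it.
2. Key disconnection: both tetrahydrofuran rings of the 3,7-dioxabicyclo[3.3.0]octane core are opened at once (bonds C8–C8' and C7–O) to an open-chain epoxy cinnamyl ether. In the forward sense a Ti(III) radical–polar cascade closes ring O–C7'–C8'–C8–C9 first. It then closes ring C7–O–C9'–C8'–C8 as the last ring of the skeleton.
3. Enabling feature: the bond C8–C8' shared by the two rings has C9'H2–O on one side, so C8', C9' and that O can be stored as an oxirane (latent C8' radical plus C9' alkoxide). On the other side it has benzylic C7 on the 4-alkoxy-3-methoxyphenyl ring B, so C8=C7 is a styrene-type radical acceptor. The resulting C7 radical is easily raised to a p-alkoxybenzyl electrophile that the C9' oxygen captures.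
4. The ether bond O–C9 leads back to an erythro epoxy alcohol and a cinnamyl bromide that already carries the side chain. The epoxy alcohol comes from a Sharpless kinetic resolution, and its carbinol centre C7' is the only stereocentre that steers C8', C8 and C7.
5. The side chain comes from an Evans syn aldol of a ferulate-derived aryloxyacetyl imide (sets C8'') with O-TIPS-vanillin, followed by Mitsunobu inversion at C7'' (threo to erythro). O-TIPS-vanillin feeds both halves.

Key step: step 14

Remark (numbering and reading of the structure): lignan numbering is used.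
- Ring B with C7–C9 is the ether-bearing aryl group and its C3 chain.
- Ring A with C7'–C9' is the free guaiacyl half of the bicycle.
- Ring C with C7''–C9'' is the guaiacylglycerol unit.
- The SMILES is read as 7R,8S,7'R,8'S (the (−)-pinoresinol series, both aryl groups exo) and 7''R,8''S (erythro).

## Route

Step 1
Reactants: 1 vanillin
Product: 2 3-methoxy-4-(triisopropylsilyloxy)benzaldehyde (O-TIPS-vanillin)
Conditions: TIPSCl, imidazole, DMF, rt
Reagents that add atoms: triisopropylsilyl chloride, CC(C)[Si](Cl)(C(C)C)C(C)C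
Why: Imidazole-promoted silylation of a phenol; the bulky TIPS ether is chosen because it should survive Grignard, alkoxide, borohydride and carbonate conditions and falls to fluoride at the end.

Step 2
Reactants: 2 O-TIPS-vanillin
Product: 3 rac-1-[3-methoxy-4-(triisopropylsilyloxy)phenyl]prop-2-en-1-ol
Conditions: vinylMgBr, THF, −78 → 0 °C; aq NH4Cl
Reagents that add atoms: vinylmagnesium bromide, C=C[Mg]Br
Why: Grignard 1,2-addition to a non-enolisable aldehyde gives the racemic aryl vinyl carbinol that the next step resolves.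

Step 3
Reactants: 3 racemic aryl vinyl carbinol
Product: 4 (S)-[3-methoxy-4-(triisopropylsilyloxy)phenyl][(2R)-oxiran-2-yl]methanol (erythro epoxy alcohol)
Conditions: Ti(OiPr)4 (0.15 equiv), L-(+)-DIPT (0.2 equiv), t-BuOOH (0.45 equiv, decane), 4 Å MS, CH2Cl2, −20 °C
Reagents that add atoms: tert-butyl hydroperoxide, CC(C)(C)OO
Why: Sharpless kinetic resolution (Katsuki–Sharpless epoxidation with substoichiometric oxidant): with L-(+)-DIPT the (R)-carbinol is the fast-reacting enantiomer and is epoxidised to the erythro epoxy alcohol, which fixes C7' in the sense the target needs, while the slow (S)-carbinol stays behind and is removed by chromatography.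

Step 4
Reactants: 5 (R)-4-benzyl-1,3-oxazolidin-2-one
Product: 6 (R)-4-benzyl-3-(bromoacetyl)-1,3-oxazolidin-2-one
Conditions: n-BuLi, THF, −78 °C; BrCH2COBr, −78 → 0 °C
Reagents that add atoms: bromoacetyl bromide, BrCC(Br)=O
Why: N-acylation of the lithiated Evans oxazolidinone at the acyl bromide terminus, which reacts far faster than the alkyl bromide.

Step 5
Reactants: 6 bromoacetyl imide; 7 methyl (E)-ferulate
Product: 8 methyl (E)-3-(4-{2-[(4R)-4-benzyl-2-oxo-1,3-oxazolidin-3-yl]-2-oxoethoxy}-3-methoxyphenyl)prop-2-enoate (aryloxyacetyl imide)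
Conditions: K2CO3, acetone, rt
Reagents that add atoms: none
Why: Williamson-type SN2 of the phenol oxygen at the strongly activated α-bromo imide carbon under mild carbonate conditions that leave imide and cinnamate untouched.

Step 6
Reactants: 8 aryloxyacetyl imide; 2 O-TIPS-vanillin
Product: 11 Evans syn aldol adduct (2R,3S), via boron enolate 9 (not isolated), via boron aldolate 10 (not isolated)
Conditions: Bu2BOTf, Et3N, CH2Cl2, −78 → 0 °C; 2, −78 → 0 °C; pH 7 buffer, MeOH, 30% H2O2, 0 °C
Reagents that add atoms: none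
Why: Evans boron aldol: soft enolisation gives the (Z)-boron enolate, and the Zimmerman–Traxler chair with the dipole-opposed (R)-benzyl auxiliary should deliver the Evans syn adduct, which sets C8'' as required (S after reduction) and C7'' as S (threo).

Step 7
Reactants: 11 syn aldol adduct
Product: 12 threo-(7''S,8''S) 1,3-diol (methyl cinnamate retained)
Conditions: NaBH4, THF–H2O (4:1), 0 °C → rt
Reagents that add atoms: none
Why: Borohydride reduction of the activated N-acyl oxazolidinone in aqueous THF releases the primary alcohol without epimerisation, and the conjugated methyl ester is too unreactive to be reduced.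

Step 8
Reactants: 12 threo diol
Product: 13 threo C9''-O-TBS ether with free C7'' hydroxyl
Conditions: TBSCl (1.05 equiv), imidazole, CH2Cl2, 0 °C
Reagents that add atoms: tert-butyldimethylsilyl chloride, CC(C)(C)[Si](C)(C)Cl
Why: Sterically controlled silylation selects the primary C9'' hydroxyl over the hindered secondary benzylic one.

Step 9
Reactants: 13 threo mono-TBS alcohol
Product: 15 erythro-(7''R,8''S) mono-TBS alcohol, via nitrobenzoate 14 (not isolated)
Conditions: 4-O2NC6H4CO2H, PPh3, DIAD, toluene, −20 → 0 °C; then MeOH, K2CO3 (cat.), 0 °C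
Reagents that add atoms: 4-nitrobenzoic acid, O=C(O)c1ccc(cc1)[N+](=O)[O-]
Why: Mitsunobu reaction with an acidic carboxylic acid in a non-polar solvent at low temperature inverts C7'' by SN2 (S to R, threo to erythro), and the very labile nitrobenzoate is then removed by carbonate-catalysed transesterification in the same flask.

Step 10
Reactants: 15 erythro mono-TBS alcohol
Product: 16 erythro bis-TBS methyl cinnamate
Conditions: TBSOTf, 2,6-lutidine, CH2Cl2, −78 → 0 °C
Reagents that add atoms: tert-butyldimethylsilyl triflate, CC(C)(C)[Si](C)(C)OS(=O)(=O)C(F)(F)F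
Why: Silyl triflate/lutidine silylation of a hindered secondary alcohol; a 1,3-silyl shift in 15 would be harmless because both hydroxyls end as TBS ethers.

Step 11
Reactants: 16 bis-TBS methyl cinnamate
Product: 17 (E)-cinnamyl alcohol carrying the protected side chain
Conditions: DIBAL-H (2.5 equiv), CH2Cl2, −78 °C; Rochelle salt
Reagents that add atoms: none
Why: DIBAL-H 1,2-reduction of an α,β-unsaturated ester to the (E)-allylic alcohol, to which silyl ethers are inert.

Step 12
Reactants: 17 cinnamyl alcohol
Product: 18 (E)-cinnamyl bromide (used at once, kept cold)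
Conditions: CBr4, PPh3, 2,6-lutidine, CH2Cl2, −30 → 0 °C
Reagents that add atoms: carbon tetrabromide, BrC(Br)(Br)Br
Why: The Appel reaction turns the primary allylic alcohol into the bromide under neutral conditions, and the conjugated linear isomer is the favoured one.

Step 13
Reactants: 4 erythro epoxy alcohol; 18 cinnamyl bromide
Product: 19 open-chain epoxy cinnamyl ether (C7' S by CIP, oxirane carbon R, 7''R,8''S)
Conditions: NaH, THF–DMSO, 0 °C; then 18, Bu4NI (cat.), 0 °C → rt
Reagents that add atoms: none
Why: Williamson ether synthesis: after deprotonation the C7' oxygen attacks the primary allylic carbon C9 by SN2 without breaking a bond to any stereocentre, and any minor enantiomer of 4 becomes a separable diastereomer here.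

Step 14
Reactants: 19 epoxy cinnamyl ether
Product: 22 tetrasilylated target (7R,8S,7'R,8'S,7''R,8''S), via benzyltitanium alkoxide 20 (not isolated), via benzylic iodide 21 (not isolated)
Conditions: Cp2TiCl2 (3 equiv), Zn dust, THF, rt (green Cp2TiCl, decanted from Zn), added dropwise to 19 in THF, rt; then I2 (1.5 equiv), rt → 40 °C; aq Na2S2O3
Reagents that add atoms: none
Why: Cp2TiCl transfers one electron to the oxirane and cleaves the C8'–O bond to give the secondary C8' radical with C9'–O–Ti(IV); this radical adds 5-exo-trig to C8 of the (E)-cinnamyl double bond (first ring O–C7'–C8'–C8–C9), a second Cp2TiCl captures the benzylic C7 radical, iodine converts C7–Ti into C7–I, and the C9' titanium alkoxide displaces iodide (5-exo-tet, or 5-exo-trig on the p-alkoxybenzyl cation) to close ring C7–O–C9'–C8'–C8 last. The closest known reaction type is the titanocene(III) (Nugent–RajanBabu) radical cyclisation of epoxy cinnamyl ethers with iodine termination, established for 2,6-diaryl-3,7-dioxabicyclo[3.3.0]octanes. C8' and C8 are controlled by C7': in the Beckwith–Houk chair transition state the ring-A aryl group is pseudo-equatorial, so C9' ends trans to it and the new C8 substituent cis to C9', and because C8' is planar in the radical the oxirane configuration has no influence. C7 is set in the second closure, where only the cis-fused bicycle can form and the ring-B aryl group takes the exo (convex) position, an outcome that an SN1-type closure reaches as well. The step needs oxirane opening to the secondary rather than the primary radical, 5-exo rather than 6-endo addition (secured by the aryl group on C7, which makes the 5-exo radical benzylic) and cyclisation faster than reduction of the C8' radical (secured by slow addition of Cp2TiCl). Silyl ethers, aryl ethers and the β-aryl ether side chain offer nothing that Ti(III), ZnCl2 or I2 in THF should attack at this temperature, and the product is an isomer of 19.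

Step 15
Reactants: 22 tetrasilylated target
Product: 23 target, (7R,8S,7'R,8'S)-pinoresinol 4-O-[(7''R,8''S)-guaiacylglycer-8''-yl] ether
Conditions: TBAF (6 equiv), AcOH (6 equiv), THF, 0 °C → rt
Reagents that add atoms: none
Why: Fluoride-driven cleavage of all four silyl ethers under acetic acid buffering, conditions that should neither ionise the benzylic C–O bonds of the bicycle or of C7'' nor generate a quinone methide.

## Compound list

1 | vanillin | COc1cc(C=O)ccc1O | starting material
2 | 3-methoxy-4-(triisopropylsilyloxy)benzaldehyde | COc1cc(C=O)ccc1O[Si](C(C)C)(C(C)C)C(C)C | intermediate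
3 | rac-1-[3-methoxy-4-(triisopropylsilyloxy)phenyl]prop-2-en-1-ol | COc1cc(C(O)C=C)ccc1O[Si](C(C)C)(C(C)C)C(C)C | intermediate
4 | (S)-[3-methoxy-4-(triisopropylsilyloxy)phenyl][(2R)-oxiran-2-yl]methanol | COc1cc([C@H](O)[C@H]2CO2)ccc1O[Si](C(C)C)(C(C)C)C(C)C | intermediate
5 | (R)-4-benzyl-1,3-oxazolidin-2-one | O=C1N[C@H](Cc2ccccc2)CO1 | starting material
6 | (R)-4-benzyl-3-(bromoacetyl)-1,3-oxazolidin-2-one | BrCC(=O)N1[C@H](Cc2ccccc2)COC1=O | intermediate
7 | methyl (E)-ferulate | COC(=O)/C=C/c1ccc(O)c(OC)c1 | starting material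
8 | aryloxyacetyl imide of methyl ferulate, (4R)-auxiliary | COC(=O)/C=C/c1ccc(OCC(=O)N2[C@H](Cc3ccccc3)COC2=O)c(OC)c1 | intermediate
9 | (Z)-dibutylboron enolate of 8 | COC(=O)/C=C/c1ccc(O/C=C(\OB(CCCC)CCCC)N2[C@H](Cc3ccccc3)COC2=O)c(OC)c1 | intermediate
10 | dibutylboron aldolate of 11 | COC(=O)/C=C/c1ccc(O[C@H]([C@@H](OB(CCCC)CCCC)c2ccc(O[Si](C(C)C)(C(C)C)C(C)C)c(OC)c2)C(=O)N3[C@H](Cc4ccccc4)COC3=O)c(OC)c1 | intermediate
11 | Evans syn aldol adduct, (2R,3S)-2-aryloxy-3-hydroxy-3-arylpropanoyl imide | COC(=O)/C=C/c1ccc(O[C@H]([C@@H](O)c2ccc(O[Si](C(C)C)(C(C)C)C(C)C)c(OC)c2)C(=O)N3[C@H](Cc4ccccc4)COC3=O)c(OC)c1 | intermediate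
12 | methyl (E)-3-(4-{[(1S,2S)-1,3-dihydroxy-1-(3-methoxy-4-TIPSO-phenyl)propan-2-yl]oxy}-3-methoxyphenyl)prop-2-enoate (threo) | COC(=O)/C=C/c1ccc(O[C@H]([C@@H](O)c2ccc(O[Si](C(C)C)(C(C)C)C(C)C)c(OC)c2)CO)c(OC)c1 | intermediate
13 | threo (1S,2S) alcohol with the primary OH as TBS ether | COC(=O)/C=C/c1ccc(O[C@H]([C@@H](O)c2ccc(O[Si](C(C)C)(C(C)C)C(C)C)c(OC)c2)CO[Si](C)(C)C(C)(C)C)c(OC)c1 | intermediate
14 | erythro (1R,2S) 4-nitrobenzoate | COC(=O)/C=C/c1ccc(O[C@H]([C@H](OC(=O)c3ccc(cc3)[N+](=O)[O-])c2ccc(O[Si](C(C)C)(C(C)C)C(C)C)c(OC)c2)CO[Si](C)(C)C(C)(C)C)c(OC)c1 | intermediate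
15 | erythro (1R,2S) alcohol with the primary OH as TBS ether | COC(=O)/C=C/c1ccc(O[C@H]([C@H](O)c2ccc(O[Si](C(C)C)(C(C)C)C(C)C)c(OC)c2)CO[Si](C)(C)C(C)(C)C)c(OC)c1 | intermediate
16 | erythro (1R,2S) bis-TBS methyl cinnamate | COC(=O)/C=C/c1ccc(O[C@H]([C@H](O[Si](C)(C)C(C)(C)C)c2ccc(O[Si](C(C)C)(C(C)C)C(C)C)c(OC)c2)CO[Si](C)(C)C(C)(C)C)c(OC)c1 | intermediate
17 | (E)-cinnamyl alcohol with protected erythro side chain | OC/C=C/c1ccc(O[C@H]([C@H](O[Si](C)(C)C(C)(C)C)c2ccc(O[Si](C(C)C)(C(C)C)C(C)C)c(OC)c2)CO[Si](C)(C)C(C)(C)C)c(OC)c1 | intermediate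
18 | (E)-cinnamyl bromide with protected erythro side chain | BrC/C=C/c1ccc(O[C@H]([C@H](O[Si](C)(C)C(C)(C)C)c2ccc(O[Si](C(C)C)(C(C)C)C(C)C)c(OC)c2)CO[Si](C)(C)C(C)(C)C)c(OC)c1 | intermediate
19 | epoxy cinnamyl ether (open-chain cascade precursor) | COc1cc([C@H](OC/C=C/c3ccc(O[C@H]([C@H](O[Si](C)(C)C(C)(C)C)c4ccc(O[Si](C(C)C)(C(C)C)C(C)C)c(OC)c4)CO[Si](C)(C)C(C)(C)C)c(OC)c3)[C@H]2CO2)ccc1O[Si](C(C)C)(C(C)C)C(C)C | intermediate
20 | monocyclic tetrahydrofuran with C7–TiCp2Cl and C9'–O–TiCp2Cl (drawn in ionic form, C7 undefined) | COc1cc([CH-][C@@H]2CO[C@@H](c3ccc(O[Si](C(C)C)(C(C)C)C(C)C)c(OC)c3)[C@@H]2C[O-])ccc1O[C@H]([C@H](O[Si](C)(C)C(C)(C)C)c4ccc(O[Si](C(C)C)(C(C)C)C(C)C)c(OC)c4)CO[Si](C)(C)C(C)(C)C.[Cl-].[Cl-].[cH-]1cccc1.[cH-]1cccc1.[cH-]1cccc1.[cH-]1cccc1.[Ti+4].[Ti+4] | intermediate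
21 | monocyclic tetrahydrofuran with C7–I and C9'–O–TiCp2Cl (drawn in ionic form, C7 undefined) | COc1cc(C(I)[C@@H]2CO[C@@H](c3ccc(O[Si](C(C)C)(C(C)C)C(C)C)c(OC)c3)[C@@H]2C[O-])ccc1O[C@H]([C@H](O[Si](C)(C)C(C)(C)C)c4ccc(O[Si](C(C)C)(C(C)C)C(C)C)c(OC)c4)CO[Si](C)(C)C(C)(C)C.[Cl-].[cH-]1cccc1.[cH-]1cccc1.[Ti+4] | intermediate
22 | target with both phenols as TIPS ethers and both alcohols as TBS ethers | COc1cc([C@@H](O[Si](C)(C)C(C)(C)C)[C@H](CO[Si](C)(C)C(C)(C)C)Oc2ccc([C@@H]3OC[C@@H]4[C@H]3CO[C@H]4c3ccc(O[Si](C(C)C)(C(C)C)C(C)C)c(OC)c3)cc2OC)ccc1O[Si](C(C)C)(C(C)C)C(C)C | intermediate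
23 | CNP0172915.1, (7R,8S,7'R,8'S)-pinoresinol 4-O-[(7''R,8''S)-guaiacylglycer-8''-yl] ether | COc1cc([C@@H](O)[C@H](CO)Oc2ccc([C@@H]3OC[C@@H]4[C@H]3CO[C@H]4c3ccc(O)c(OC)c3)cc2OC)ccc1O | target

## Summary

Total step count: 15.
Longest linear sequence: 12 steps (steps 4–15, from 5).

## Steps most likely to fail

**1. Step 14.**
- What may go wrong: reduction or hydrogen abstraction at the C8' or C7 radical before the second closure, sluggish iodinolysis of the benzylic titanium species, or poor facial selectivity in the 5-exo addition.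
- Fallback: the cascade is split into a radical stage and a separate oxidative polar stage.
- Setting out from 19, the same Ti(III) cyclisation is ended by a proton quench (aq NaH2PO4). This should give the monocyclic 2-aryl-3-hydroxymethyl-4-benzyl tetrahydrofuran F1, which can be purified and checked for relative configuration.
- DDQ (CH2Cl2, 4 Å MS, 0 °C) then abstracts hydride from C7H2 next to ring B, the only dialkoxy and therefore most electron-rich arene.
- The C9' hydroxyl traps the p-alkoxybenzyl cation (oxidative benzylic C–H etherification). The same ring is closed last, and the route is rejoined at 22.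

**2. Step 9.**
- What may go wrong: ionisation of the activated, electron-rich benzylic alcohol (SN1 leakage with partial retention) or elimination.
- Fallback: neighbouring-group inversion that profits from ionisation instead of suffering from it.
- Setting out from 12, the primary hydroxyl is carbonated selectively (Boc2O, 1-methylimidazole, toluene, 0 °C) to the primary tert-butyl carbonate F2.
- MsCl/Et3N (CH2Cl2, −20 °C → rt) activates C7''–OH. The Boc carbonyl oxygen closes a six-membered ring at C7'' with loss of isobutene.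
- This should give the trans-(4R,5S)-4-aryl-5-aryloxy-1,3-dioxan-2-one F3. Both the SN2 and the SN1 mode favour it, because the erythro isomer is the diequatorial one.
- K2CO3/MeOH opens the carbonate to the erythro diol F4. Double silylation (TBSOTf, 2,6-lutidine) rejoins the route at 16.

**3. Step 13.**
- What may go wrong: solvolysis or ionisation of the electron-rich cinnamyl bromide, Payne rearrangement of the epoxy alkoxide, or silyl transfer from a phenol oxygen to the alkoxide.
- Fallback: replacement of the SN2 alkylation by a palladium-catalysed allylic etherification.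
- Setting out from 17, acetylation (Ac2O, pyridine) gives the cinnamyl acetate F5.
- F5 is coupled with the zinc alkoxide of 4 (Et2Zn 0.5 equiv, Pd(OAc)2, 2-(di-tert-butylphosphino)biphenyl, THF, rt) through the linear-selective π-cinnamyl palladium complex (Tsuji–Trost type). The route is rejoined at 19.

## Further compounds

F1 | step 14 | monocyclic (2-aryl-3-hydroxymethyl-4-benzyl)tetrahydrofuran, protected | COc1cc(C[C@@H]2CO[C@@H](c3ccc(O[Si](C(C)C)(C(C)C)C(C)C)c(OC)c3)[C@@H]2CO)ccc1O[C@H]([C@H](O[Si](C)(C)C(C)(C)C)c4ccc(O[Si](C(C)C)(C(C)C)C(C)C)c(OC)c4)CO[Si](C)(C)C(C)(C)C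
F2 | step 9 | threo (1S,2S) alcohol with the primary OH as tert-butyl carbonate | COC(=O)/C=C/c1ccc(O[C@H]([C@@H](O)c2ccc(O[Si](C(C)C)(C(C)C)C(C)C)c(OC)c2)COC(=O)OC(C)(C)C)c(OC)c1
F3 | step 9 | trans-(4R,5S)-4-aryl-5-aryloxy-1,3-dioxan-2-one | COC(=O)/C=C/c1ccc(O[C@H]3COC(=O)O[C@@H]3c2ccc(O[Si](C(C)C)(C(C)C)C(C)C)c(OC)c2)c(OC)c1
F4 | step 9 | erythro (1R,2S) 1,3-diol | COC(=O)/C=C/c1ccc(O[C@H]([C@H](O)c2ccc(O[Si](C(C)C)(C(C)C)C(C)C)c(OC)c2)CO)c(OC)c1
F5 | step 13 | (E)-cinnamyl acetate with protected erythro side chain | CC(=O)OC/C=C/c1ccc(O[C@H]([C@H](O[Si](C)(C)C(C)(C)C)c2ccc(O[Si](C(C)C)(C(C)C)C(C)C)c(OC)c2)CO[Si](C)(C)C(C)(C)C)c(OC)c1
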